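## Retrosynthetic overview

1. Target ⇐ loss of an O3 triethylsilyl group ⇐ ten-membered ring and trans-γ-lactone closed together by a chromium-mediated intramolecular allylation (C6–C7) of a Z-enal / 2-(bromomethyl)enoate that already carries the O8 ester and the 1,10-oxirane.
2. Allylic bromide and O8 ester ⇐ SN2' bromide opening of an acrylate-conjugated oxirane, then esterification with (2R,3S)-2,3-dimethyloxirane-2-carboxylic acid (organocatalytic epoxidation of tiglic aldehyde, then oxidation).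
3. C1, C10 and C8 ⇐ one Shi epoxidation of a triene ester made by Morita–Baylis–Hillman reaction and dehydration at the C7 aldehyde.
4. C2–C3 bond and first stereocentre (C3) ⇐ proposed enantioselective vinylogous phase-transfer alkylation of 4-methylfuran-2(5H)-one with an allylic chloride from geranyl chloride; the butenolide fixes the 4Z olefin.
5. Ring order: butenolide (opened to the Z-diol) → two oxiranes → carbocycle and α-methylene lactone in the same step.

Assumption: carbons are referred to by germacrane numbers (ring C1–C10, C14 on C10, C15 on C4, C11–C13 the acrylate unit); the SMILES is read as (1R,3S,4Z,6R,7R,8R,10R) with a (2R,3S)-2,3-dimethyloxirane-2-carboxylate (cis-dimethyl) on O8.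

## Route

Step 1
Reactants: 1 geranyl chloride, (2E)-1-chloro-3,7-dimethylocta-2,6-diene
Product: 3 (2E)-1-chloro-6,6-dimethoxy-3-methylhex-2-ene, via chloro aldehyde 2 (not isolated)
Conditions: O3, CH2Cl2, −78 °C; PPh3; then HC(OMe)3, PPTS, CH2Cl2, 0 °C
Reagents that add atoms: trimethyl orthoformate, COC(OC)OC
Why: Ozonolysis is selective for the remote, electron-rich 6,7-olefin because the 2,3-olefin is deactivated by the allylic chloride, and acid-catalysed acetalisation masks C7 for the basic alkylation that follows.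

Step 2
Reactants: 3 (2E)-1-chloro-6,6-dimethoxy-3-methylhex-2-ene; 4 4-methylfuran-2(5H)-one
Product: 5 (5S)-5-[(2E)-6,6-dimethoxy-3-methylhex-2-en-1-yl]-4-methylfuran-2(5H)-one
Conditions: 4 (2 equiv), Cs2CO3, NaI (10 mol %), N-(9-anthracenylmethyl)-9-deoxy-9-epi-{3-[3,5-bis(trifluoromethyl)phenyl]ureido}cinchonidinium or -cinchoninium bromide (10 mol %, whichever pseudoenantiomer delivers 5), toluene/CH2Cl2, −40 °C
Reagents that add atoms: none
Why: Proposed new method: enantioselective vinylogous SN2 alkylation of a butenolide under bifunctional chiral ammonium phase-transfer catalysis – Cs2CO3 deprotonates 4 at C5 to the aromatic 2-furanolate, the cinchona ammonium cation ion-pairs with it while the urea N–H groups bind the enolate oxygen and shield the O–C2–C3 edge and one face, and the allylic iodide formed in situ from 3 is attacked by C5 (largest HOMO coefficient, conjugated product) with retention of the E olefin, forming C2–C3 and setting C3 as S (the pseudoenantiomer is chosen to give this sense); low temperature and incomplete conversion limit re-deprotonation of the more hindered product; the closest known reactions are asymmetric phase-transfer alkylation of glycine imine esters and the C5-selective organocatalytic vinylogous Michael, Mannich and Morita–Baylis–Hillman-carbonate alkylations of butenolides, with silver-promoted C5 alkylation of 2-silyloxyfurans as racemic precedent.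

Step 3
Reactants: 5 (5S)-5-[(2E)-6,6-dimethoxy-3-methylhex-2-en-1-yl]-4-methylfuran-2(5H)-one
Product: 6 (2Z,4S,6E)-10,10-dimethoxy-3,7-dimethyldeca-2,6-diene-1,4-diol
Conditions: i-Bu2AlH (3 equiv), CH2Cl2, −78 → 0 °C; aq. KNaC4H4O6
Reagents that add atoms: none
Why: Hydride reduction of the butenolide through the lactol gives the Z-2-ene-1,4-diol; the Z geometry is inherited from the ring and neither C3 nor the acetal is touched.

Step 4
Reactants: 6 (2Z,4S,6E)-10,10-dimethoxy-3,7-dimethyldeca-2,6-diene-1,4-diol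
Product: 7 (2Z,4S,6E)-10,10-dimethoxy-3,7-dimethyl-1,4-bis(triethylsilyloxy)deca-2,6-diene
Conditions: Et3SiCl (2.4 equiv), imidazole, DMF, 0 °C
Reagents that add atoms: chlorotriethylsilane, CC[Si](Cl)(CC)CC
Why: Silyl ether formation protects both hydroxyls, so that O3 cannot form a lactol with C6 later and the primary allylic ether can be oxidised selectively.

Step 5
Reactants: 7 (2Z,4S,6E)-10,10-dimethoxy-3,7-dimethyl-1,4-bis(triethylsilyloxy)deca-2,6-diene
Product: 8 (4E,7S,8Z)-4,8-dimethyl-7,10-bis(triethylsilyloxy)deca-4,8-dienal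
Conditions: Et3SiOTf, 2,4,6-collidine, CH2Cl2, 0 °C; then H2O
Reagents that add atoms: water, O
Why: Silyl triflate/collidine acetal cleavage (pyridinium intermediate hydrolysed by water) unmasks the C7 aldehyde under non-acidic conditions that leave both silyl ethers in place.

Step 6
Reactants: 8 (4E,7S,8Z)-4,8-dimethyl-7,10-bis(triethylsilyloxy)deca-4,8-dienal; 9 methyl acrylate
Product: 10 methyl (3RS,6E,9S,10Z)-3-hydroxy-6,10-dimethyl-2-methylidene-9,12-bis(triethylsilyloxy)dodeca-6,10-dienoate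
Conditions: DABCO (1 equiv), 9 (10 equiv), MeOH (cat.), rt, 4 d
Reagents that add atoms: none
Why: The Morita–Baylis–Hillman reaction attaches C11–C13 to C7; the new carbinol centre does not matter because it becomes sp2 in the next step.

Step 7
Reactants: 10 methyl (3RS,6E,9S,10Z)-3-hydroxy-6,10-dimethyl-2-methylidene-9,12-bis(triethylsilyloxy)dodeca-6,10-dienoate
Product: 12 methyl (3E,6E,9S,10Z)-6,10-dimethyl-2-methylidene-9,12-bis(triethylsilyloxy)dodeca-3,6,10-trienoate, via mesylate 11 (not isolated)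
Conditions: MsCl, Et3N, CH2Cl2, −20 °C; then DBU, rt
Reagents that add atoms: none
Why: Mesylation and base-induced elimination can only occur toward C8 and give the conjugated E-2-alkenylacrylate.

Step 8
Reactants: 12 methyl (3E,6E,9S,10Z)-6,10-dimethyl-2-methylidene-9,12-bis(triethylsilyloxy)dodeca-3,6,10-trienoate
Product: 13 methyl 2-[(2R,3R)-3-({(2R,3R)-2-methyl-3-[(2S,3Z)-3-methyl-2,5-bis(triethylsilyloxy)pent-3-en-1-yl]oxiran-2-yl}methyl)oxiran-2-yl]prop-2-enoate
Conditions: D-fructose-derived Shi ketone (1,2:4,5-di-O-isopropylidene-β-D-erythro-hexo-2,3-diulo-2,6-pyranose, 40 mol %), KHSO5 (as 2KHSO5·KHSO4·K2SO4), K2CO3, Bu4NHSO4, MeCN/CH2(OMe)2, aq. Na2B4O7 buffer, 0 °C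
Reagents that add atoms: potassium peroxymonosulfate, [K+].[O-]S(=O)(=O)OO
Why: Shi asymmetric epoxidation (chiral dioxirane, spiro transition state) gives R,R-oxiranes from trans-disubstituted and trisubstituted E-olefins, so C8 (with transient C7) and C1/C10 are set in one operation, while the acrylate double bond and the Z-olefin flanked by two allylic silyloxy groups are too electron-poor and hindered to react.

Step 9
Reactants: 13 methyl 2-[(2R,3R)-3-({(2R,3R)-2-methyl-3-[(2S,3Z)-3-methyl-2,5-bis(triethylsilyloxy)pent-3-en-1-yl]oxiran-2-yl}methyl)oxiran-2-yl]prop-2-enoate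
Product: 14 methyl (2Z,4R)-2-(bromomethyl)-4-hydroxy-5-{(2R,3R)-2-methyl-3-[(2S,3Z)-3-methyl-2,5-bis(triethylsilyloxy)pent-3-en-1-yl]oxiran-2-yl}pent-2-enoate
Conditions: LiBr, AcOH, THF, 0 °C
Reagents that add atoms: lithium bromide, [Li+].[Br-]
Why: Acid-assisted SN2' opening of the acrylate-conjugated oxirane by bromide at C13 is much faster than opening of the isolated trisubstituted oxirane, leaves the C8–O bond (R) intact and gives the preferred Z-2-(bromomethyl)enoate.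

Step 10
Reactants: 15 tiglic aldehyde, (2E)-2-methylbut-2-enal
Product: 16 (2R,3S)-2,3-dimethyloxirane-2-carbaldehyde
Conditions: 9-amino-9-deoxy-epi-quinine (10 mol %), (R)-3,3'-bis(2,4,6-triisopropylphenyl)-1,1'-binaphthyl-2,2'-diyl hydrogen phosphate (20 mol %), 50% aq. H2O2, THF, 40 °C
Reagents that add atoms: hydrogen peroxide, OO
Why: Iminium-catalysed asymmetric epoxidation of an α-branched enal (conjugate hydroperoxide addition, then ring closure) keeps the E-derived geometry, so the two methyl groups end up cis; the amine/phosphate pair (quinine- or quinidine-derived) is chosen to give 2R,3S.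

Step 11
Reactants: 16 (2R,3S)-2,3-dimethyloxirane-2-carbaldehyde
Product: 17 (2R,3S)-2,3-dimethyloxirane-2-carboxylic acid
Conditions: NaClO2, NaH2PO4, 2-methylbut-2-ene, t-BuOH/H2O, 0 °C
Reagents that add atoms: sodium chlorite, [Na+].[O-]Cl=O
Why: Pinnick oxidation converts the aldehyde into the acid without epimerisation or oxirane opening.

Step 12
Reactants: 14 methyl (2Z,4R)-2-(bromomethyl)-4-hydroxy-5-{(2R,3R)-2-methyl-3-[(2S,3Z)-3-methyl-2,5-bis(triethylsilyloxy)pent-3-en-1-yl]oxiran-2-yl}pent-2-enoate; 17 (2R,3S)-2,3-dimethyloxirane-2-carboxylic acid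
Product: 18 methyl (2Z,4R)-2-(bromomethyl)-4-{[(2R,3S)-2,3-dimethyloxirane-2-carbonyl]oxy}-5-{(2R,3R)-2-methyl-3-[(2S,3Z)-3-methyl-2,5-bis(triethylsilyloxy)pent-3-en-1-yl]oxiran-2-yl}pent-2-enoate
Conditions: 17, 2,4,6-Cl3C6H2COCl, Et3N, THF, 0 °C; then 14, DMAP (cat.), toluene, 0 °C
Reagents that add atoms: none
Why: Yamaguchi esterification acylates O8 with retention at C8 and at both oxirane centres of the acid.

Step 13
Reactants: 18 methyl (2Z,4R)-2-(bromomethyl)-4-{[(2R,3S)-2,3-dimethyloxirane-2-carbonyl]oxy}-5-{(2R,3R)-2-methyl-3-[(2S,3Z)-3-methyl-2,5-bis(triethylsilyloxy)pent-3-en-1-yl]oxiran-2-yl}pent-2-enoate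
Product: 19 methyl (2Z,4R)-2-(bromomethyl)-4-{[(2R,3S)-2,3-dimethyloxirane-2-carbonyl]oxy}-5-{(2R,3R)-2-methyl-3-[(2S,3Z)-3-methyl-5-oxo-2-(triethylsilyloxy)pent-3-en-1-yl]oxiran-2-yl}pent-2-enoate
Conditions: (COCl)2, DMSO, CH2Cl2, −78 °C; Et3N, −78 → −20 °C
Reagents that add atoms: none
Why: Under Swern conditions a primary triethylsilyl ether is cleaved and oxidised in one step while the secondary silyl ether survives, giving the Z-enal at low temperature without isomerisation.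

Step 14
Reactants: 19 methyl (2Z,4R)-2-(bromomethyl)-4-{[(2R,3S)-2,3-dimethyloxirane-2-carbonyl]oxy}-5-{(2R,3R)-2-methyl-3-[(2S,3Z)-3-methyl-5-oxo-2-(triethylsilyloxy)pent-3-en-1-yl]oxiran-2-yl}pent-2-enoate
Product: 21 (1R,3S,4Z,6R,7R,8R,10R)-1,10-epoxy-3-(triethylsilyloxy)germacra-4,11(13)-dien-12,6-olid-8-yl (2R,3S)-2,3-dimethyloxirane-2-carboxylate, via hydroxy ester 20 (not isolated)
Conditions: CrCl2 (8 equiv), DMF/THF, 2 mM, rt, slow addition; aq. NH4Cl
Reagents that add atoms: none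
Why: Intramolecular Nozaki–Hiyama–Kishi (chromium Barbier) allylation – the 2-(alkoxycarbonyl)allyl species of trivalent chromium attacks the Z-enal through C7 in a six-membered transition state, the ring chain and the C8 centre are expected to place H6 and H7 trans (6R,7R), and the C6 chromium alkoxide closes the γ-lactone onto the methyl ester.

Step 15
Reactants: 21 (1R,3S,4Z,6R,7R,8R,10R)-1,10-epoxy-3-(triethylsilyloxy)germacra-4,11(13)-dien-12,6-olid-8-yl (2R,3S)-2,3-dimethyloxirane-2-carboxylate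
Product: 22 (1R,3S,4Z,6R,7R,8R,10R)-1,10-epoxy-3-hydroxygermacra-4,11(13)-dien-12,6-olid-8-yl (2R,3S)-2,3-dimethyloxirane-2-carboxylate (target)
Conditions: HF·pyridine, pyridine, THF, 0 °C
Reagents that add atoms: none
Why: Fluoride-driven desilylation under pyridine-buffered conditions frees O3 without opening either oxirane or adding to the α-methylene lactone.

## Compound list

1 | geranyl chloride, (2E)-1-chloro-3,7-dimethylocta-2,6-diene | CC(C)=CCC/C(C)=C/CCl | starting material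
2 | (4E)-6-chloro-4-methylhex-4-enal | O=CCC/C(C)=C/CCl | intermediate
3 | (2E)-1-chloro-6,6-dimethoxy-3-methylhex-2-ene | COC(OC)CC/C(C)=C/CCl | intermediate
4 | 4-methylfuran-2(5H)-one | CC1=CC(=O)OC1 | starting material
5 | (5S)-5-[(2E)-6,6-dimethoxy-3-methylhex-2-en-1-yl]-4-methylfuran-2(5H)-one | O=C1C=C(C)[C@H](C/C=C(\C)CCC(OC)OC)O1 | intermediate
6 | (2Z,4S,6E)-10,10-dimethoxy-3,7-dimethyldeca-2,6-diene-1,4-diol | OC/C=C(/C)[C@@H](O)C/C=C(\C)CCC(OC)OC | intermediate
7 | (2Z,4S,6E)-10,10-dimethoxy-3,7-dimethyl-1,4-bis(triethylsilyloxy)deca-2,6-diene | CC[Si](CC)(CC)OC/C=C(/C)[C@@H](O[Si](CC)(CC)CC)C/C=C(\C)CCC(OC)OC | intermediate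
8 | (4E,7S,8Z)-4,8-dimethyl-7,10-bis(triethylsilyloxy)deca-4,8-dienal | CC[Si](CC)(CC)OC/C=C(/C)[C@@H](O[Si](CC)(CC)CC)C/C=C(\C)CCC=O | intermediate
9 | methyl acrylate | C=CC(=O)OC | starting material
10 | methyl (3RS,6E,9S,10Z)-3-hydroxy-6,10-dimethyl-2-methylidene-9,12-bis(triethylsilyloxy)dodeca-6,10-dienoate | CC[Si](CC)(CC)OC/C=C(/C)[C@@H](O[Si](CC)(CC)CC)C/C=C(\C)CCC(O)C(=C)C(=O)OC | intermediate
11 | methyl (3RS,6E,9S,10Z)-3-(methanesulfonyloxy)-6,10-dimethyl-2-methylidene-9,12-bis(triethylsilyloxy)dodeca-6,10-dienoate | CC[Si](CC)(CC)OC/C=C(/C)[C@@H](O[Si](CC)(CC)CC)C/C=C(\C)CCC(OS(C)(=O)=O)C(=C)C(=O)OC | intermediate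
12 | methyl (3E,6E,9S,10Z)-6,10-dimethyl-2-methylidene-9,12-bis(triethylsilyloxy)dodeca-3,6,10-trienoate | CC[Si](CC)(CC)OC/C=C(/C)[C@@H](O[Si](CC)(CC)CC)C/C=C(\C)C/C=C/C(=C)C(=O)OC | intermediate
13 | methyl 2-[(2R,3R)-3-({(2R,3R)-2-methyl-3-[(2S,3Z)-3-methyl-2,5-bis(triethylsilyloxy)pent-3-en-1-yl]oxiran-2-yl}methyl)oxiran-2-yl]prop-2-enoate | CC[Si](CC)(CC)OC/C=C(/C)[C@@H](O[Si](CC)(CC)CC)C[C@H]1O[C@]1(C)C[C@H]1O[C@@H]1C(=C)C(=O)OC | intermediate
14 | methyl (2Z,4R)-2-(bromomethyl)-4-hydroxy-5-{(2R,3R)-2-methyl-3-[(2S,3Z)-3-methyl-2,5-bis(triethylsilyloxy)pent-3-en-1-yl]oxiran-2-yl}pent-2-enoate | CC[Si](CC)(CC)OC/C=C(/C)[C@@H](O[Si](CC)(CC)CC)C[C@H]1O[C@]1(C)C[C@@H](O)/C=C(\CBr)C(=O)OC | intermediate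
15 | tiglic aldehyde, (2E)-2-methylbut-2-enal | C/C=C(\C)C=O | starting material
16 | (2R,3S)-2,3-dimethyloxirane-2-carbaldehyde | O=C[C@]1(C)O[C@H]1C | intermediate
17 | (2R,3S)-2,3-dimethyloxirane-2-carboxylic acid | OC(=O)[C@]1(C)O[C@H]1C | intermediate
18 | methyl (2Z,4R)-2-(bromomethyl)-4-{[(2R,3S)-2,3-dimethyloxirane-2-carbonyl]oxy}-5-{(2R,3R)-2-methyl-3-[(2S,3Z)-3-methyl-2,5-bis(triethylsilyloxy)pent-3-en-1-yl]oxiran-2-yl}pent-2-enoate | CC[Si](CC)(CC)OC/C=C(/C)[C@@H](O[Si](CC)(CC)CC)C[C@H]1O[C@]1(C)C[C@@H](OC(=O)[C@]1(C)O[C@H]1C)/C=C(\CBr)C(=O)OC | intermediate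
19 | methyl (2Z,4R)-2-(bromomethyl)-4-{[(2R,3S)-2,3-dimethyloxirane-2-carbonyl]oxy}-5-{(2R,3R)-2-methyl-3-[(2S,3Z)-3-methyl-5-oxo-2-(triethylsilyloxy)pent-3-en-1-yl]oxiran-2-yl}pent-2-enoate | O=C/C=C(/C)[C@@H](O[Si](CC)(CC)CC)C[C@H]1O[C@]1(C)C[C@@H](OC(=O)[C@]1(C)O[C@H]1C)/C=C(\CBr)C(=O)OC | intermediate
20 | methyl (1R,3S,4Z,6R,7S,8R,10R)-8-{[(2R,3S)-2,3-dimethyloxirane-2-carbonyl]oxy}-1,10-epoxy-6-hydroxy-3-(triethylsilyloxy)germacra-4,11(13)-dien-12-oate (same spatial arrangement as 21; C7 is S only because O6 carries H) | C=C(C(=O)OC)[C@H]1[C@H](O)/C=C(/C)[C@@H](O[Si](CC)(CC)CC)C[C@H]2O[C@]2(C)C[C@H]1OC(=O)[C@]1(C)O[C@H]1C | intermediate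
21 | (1R,3S,4Z,6R,7R,8R,10R)-1,10-epoxy-3-(triethylsilyloxy)germacra-4,11(13)-dien-12,6-olid-8-yl (2R,3S)-2,3-dimethyloxirane-2-carboxylate | C=C1C(=O)O[C@@H]2/C=C(/C)[C@@H](O[Si](CC)(CC)CC)C[C@H]3O[C@]3(C)C[C@@H](OC(=O)[C@]3(C)O[C@H]3C)[C@@H]12 | intermediate
22 | (1R,3S,4Z,6R,7R,8R,10R)-1,10-epoxy-3-hydroxygermacra-4,11(13)-dien-12,6-olid-8-yl (2R,3S)-2,3-dimethyloxirane-2-carboxylate | C=C1C(=O)O[C@@H]2/C=C(/C)[C@@H](O)C[C@H]3O[C@]3(C)C[C@@H](OC(=O)[C@]3(C)O[C@H]3C)[C@@H]12 | target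

## Step count and risks

Total steps: 15. Longest linear sequence: 13 (steps 1–9 and 12–15; steps 10–11 make acid 17).

**Step 2 (proposed new alkylation).** Risks are C3- instead of C5-alkylation of the furanolate, dialkylation, and racemisation of 5 by re-deprotonation. The fallback uses known chemistry, sets out from 3 and returns at 5. Methyl acetoacetate is alkylated with 3 (K2CO3, NaI, acetone) to methyl (4E)-2-acetyl-8,8-dimethoxy-5-methyloct-4-enoate F1. Krapcho dealkoxycarbonylation (LiCl, wet DMSO, 140 °C) gives (5E)-9,9-dimethoxy-6-methylnon-5-en-2-one F2. D-Proline-catalysed α-aminoxylation with nitrosobenzene at the internal α-carbon gives (3S,5E)-3-(anilinooxy)-9,9-dimethoxy-6-methylnon-5-en-2-one F3, and N–O cleavage (Zn, AcOH, THF) gives (3S,5E)-3-hydroxy-9,9-dimethoxy-6-methylnon-5-en-2-one F4. Heating F4 with (triphenylphosphoranylidene)ketene Ph3P=C=C=O in toluene (O-acylation, then intramolecular Wittig reaction) builds the butenolide 5 around the existing stereocentre.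

**Step 9 (bromide opening in the presence of the 1,10-oxirane).** Risks are competing opening of the trisubstituted oxirane and, in the esterification that follows, ring closure of the hydroxy bromide to a dihydrofuran. The fallback sets out from 13 and returns at 18 without a free hydroxy bromide. Copper-catalysed SN2' borylative opening (B2pin2, CuCl 5 mol %, Xantphos, NaOt-Bu, MeOH/THF) touches only the vinyl oxirane and gives methyl (2E,4R)-4-hydroxy-5-{(2R,3R)-2-methyl-3-[(2S,3Z)-3-methyl-2,5-bis(triethylsilyloxy)pent-3-en-1-yl]oxiran-2-yl}-2-[(4,4,5,5-tetramethyl-1,3,2-dioxaborolan-2-yl)methyl]pent-2-enoate F5. Yamaguchi esterification with 17 gives the corresponding 4-[(2R,3S)-2,3-dimethyloxirane-2-carbonyl]oxy boronate F6. Oxidation with NaBO3·4H2O in THF/H2O gives methyl (2E,4R)-4-{[(2R,3S)-2,3-dimethyloxirane-2-carbonyl]oxy}-2-(hydroxymethyl)-5-{(2R,3R)-2-methyl-3-[(2S,3Z)-3-methyl-2,5-bis(triethylsilyloxy)pent-3-en-1-yl]oxiran-2-yl}pent-2-enoate F7, and CBr4/PPh3 converts it into 18.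

**Step 14 (chromium ring closure).** Risks are the C6/C7 diastereoselectivity, which rests on analogy and is not secured, loss of the O8 acyloxy group by 1,4-elimination from the allyl-chromium species, and oligomerisation. The fallback sets out from 14, returns at 21, and closes the ring on an O8 silyl ether with the acylation moved to the end. It removes the leaving group and gives a sterically different cyclisation substrate. Silylation of 14 (Me3SiCl, imidazole, CH2Cl2) gives methyl (2Z,4R)-2-(bromomethyl)-5-{(2R,3R)-2-methyl-3-[(2S,3Z)-3-methyl-2,5-bis(triethylsilyloxy)pent-3-en-1-yl]oxiran-2-yl}-4-(trimethylsilyloxy)pent-2-enoate F8. Swern oxidation of the primary silyl ether gives methyl (2Z,4R)-2-(bromomethyl)-5-{(2R,3R)-2-methyl-3-[(2S,3Z)-3-methyl-5-oxo-2-(triethylsilyloxy)pent-3-en-1-yl]oxiran-2-yl}-4-(trimethylsilyloxy)pent-2-enoate F9. CrCl2 closure followed by a dilute citric acid work-up (which removes the trimethylsilyl group only after the 12,6-lactone has formed) gives (1R,3S,4Z,6R,7R,8R,10R)-1,10-epoxy-8-hydroxy-3-(triethylsilyloxy)germacra-4,11(13)-dien-12,6-olide F10. Yamaguchi esterification of F10 with 17 gives 21.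

## Further compounds

F1 | step 2 | methyl (4E)-2-acetyl-8,8-dimethoxy-5-methyloct-4-enoate | COC(=O)C(C(C)=O)C/C=C(\C)CCC(OC)OC
F2 | step 2 | (5E)-9,9-dimethoxy-6-methylnon-5-en-2-one | CC(=O)CC/C=C(\C)CCC(OC)OC
F3 | step 2 | (3S,5E)-3-(anilinooxy)-9,9-dimethoxy-6-methylnon-5-en-2-one | CC(=O)[C@@H](ONc1ccccc1)C/C=C(\C)CCC(OC)OC
F4 | step 2 | (3S,5E)-3-hydroxy-9,9-dimethoxy-6-methylnon-5-en-2-one | CC(=O)[C@@H](O)C/C=C(\C)CCC(OC)OC
F5 | step 9 | methyl (2E,4R)-4-hydroxy-5-{(2R,3R)-2-methyl-3-[(2S,3Z)-3-methyl-2,5-bis(triethylsilyloxy)pent-3-en-1-yl]oxiran-2-yl}-2-[(4,4,5,5-tetramethyl-1,3,2-dioxaborolan-2-yl)methyl]pent-2-enoate | CC[Si](CC)(CC)OC/C=C(/C)[C@@H](O[Si](CC)(CC)CC)C[C@H]1O[C@]1(C)C[C@@H](O)/C=C(\CB1OC(C)(C)C(C)(C)O1)C(=O)OC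
F6 | step 9 | methyl (2E,4R)-4-{[(2R,3S)-2,3-dimethyloxirane-2-carbonyl]oxy}-5-{(2R,3R)-2-methyl-3-[(2S,3Z)-3-methyl-2,5-bis(triethylsilyloxy)pent-3-en-1-yl]oxiran-2-yl}-2-[(4,4,5,5-tetramethyl-1,3,2-dioxaborolan-2-yl)methyl]pent-2-enoate | CC[Si](CC)(CC)OC/C=C(/C)[C@@H](O[Si](CC)(CC)CC)C[C@H]1O[C@]1(C)C[C@@H](OC(=O)[C@]1(C)O[C@H]1C)/C=C(\CB1OC(C)(C)C(C)(C)O1)C(=O)OC
F7 | step 9 | methyl (2E,4R)-4-{[(2R,3S)-2,3-dimethyloxirane-2-carbonyl]oxy}-2-(hydroxymethyl)-5-{(2R,3R)-2-methyl-3-[(2S,3Z)-3-methyl-2,5-bis(triethylsilyloxy)pent-3-en-1-yl]oxiran-2-yl}pent-2-enoate | CC[Si](CC)(CC)OC/C=C(/C)[C@@H](O[Si](CC)(CC)CC)C[C@H]1O[C@]1(C)C[C@@H](OC(=O)[C@]1(C)O[C@H]1C)/C=C(\CO)C(=O)OC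
F8 | step 14 | methyl (2Z,4R)-2-(bromomethyl)-5-{(2R,3R)-2-methyl-3-[(2S,3Z)-3-methyl-2,5-bis(triethylsilyloxy)pent-3-en-1-yl]oxiran-2-yl}-4-(trimethylsilyloxy)pent-2-enoate | CC[Si](CC)(CC)OC/C=C(/C)[C@@H](O[Si](CC)(CC)CC)C[C@H]1O[C@]1(C)C[C@@H](O[Si](C)(C)C)/C=C(\CBr)C(=O)OC
F9 | step 14 | methyl (2Z,4R)-2-(bromomethyl)-5-{(2R,3R)-2-methyl-3-[(2S,3Z)-3-methyl-5-oxo-2-(triethylsilyloxy)pent-3-en-1-yl]oxiran-2-yl}-4-(trimethylsilyloxy)pent-2-enoate | O=C/C=C(/C)[C@@H](O[Si](CC)(CC)CC)C[C@H]1O[C@]1(C)C[C@@H](O[Si](C)(C)C)/C=C(\CBr)C(=O)OC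
F10 | step 14 | (1R,3S,4Z,6R,7R,8R,10R)-1,10-epoxy-8-hydroxy-3-(triethylsilyloxy)germacra-4,11(13)-dien-12,6-olide | C=C1C(=O)O[C@@H]2/C=C(/C)[C@@H](O[Si](CC)(CC)CC)C[C@H]3O[C@]3(C)C[C@@H](O)[C@@H]12
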